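## Structural features

The target is an achiral, fully conjugated chain of three rings: a para-hydroxyphenyl ring (ring A), a 1,3-oxazole (ring B: O1, C2, N3, C4, C5) and a 1H-pyrrole (ring C). They are joined by two single bonds, C5 to the aryl carbon and C2 to C2' of ring C. Ring B carries no hydrogen: C5 bears ring A, C4 a chlorine and C2 ring C, while ring C carries chlorine on C3', C4' and C5' and keeps a free N–H. There is no stereocentre, so no stereochemical relationship has to be built. The fragile groups are the free phenol (it activates ring A towards electrophilic halogenation and oxidation), the acidic N–H of the polychlorinated ring C (ionised by mild base, then nucleophilic), and the four C–Cl bonds, which rule out reducing metals and hydrogenolysis. The difficulty lies less in the skeleton than in placing four chlorines on two different heterocycles, C4 of ring B in particular, without touching ring A. The key step exploits that O1–C2–N3 together with C2' is a primary carboxamide of ring C in disguise, and that C4–C5 together with ring A is an arylacetic acid in disguise. C4, lying between N3 and the benzylic C5, can therefore enter as an acyl carbon and C5 as a benzylic carbon bearing a leaving group; the oxygen left on C4 is later exchanged for chlorine.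

## Logic of the disconnections

**10 to 9.** The first cut is outside the skeleton: the phenol O–H of 10 becomes an O–acetyl bond in 9. A free phenol would make ring A the most electron-rich site of every intermediate and would itself react with acyl chlorides and POCl3; as an acetate it is a weakly deactivated spectator. Nothing is gained in size, but every earlier step becomes chemoselective. The forward step must cleave an aryl ester without disturbing C4–Cl or ring C, which calls for cold methanolysis.

**9 to 8.** The C4–Cl bond of ring B is cut and C4 is returned to the acyl oxidation level (C4=O, C5 sp3), giving 8. Cutting here means the chlorine enters at the one carbon that already carries oxygen, so there is no regiochemical choice and no electrophilic chlorine source in the presence of ring A. The gain is that ring B becomes an oxazolone that can be made by annulation. The demand is a deoxychlorination of an enolisable oxazol-4-one, which has to proceed by addition–elimination at C4 under acidic, anhydrous conditions that the acetate tolerates.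

**8 to 2 and 6 (through 7).** Ring B is opened at N3–C4 and at O1–C5. These two bonds divide the molecule into halves of similar size: N3 and O1 are the nitrogen and oxygen of one carboxamide in 2, and C4 and C5 are the acyl carbon and the α-carbon of 6. One ring and two bonds are made in a single operation and the synthesis becomes convergent. The forward step must acylate the carboxamide nitrogen (giving 7) and then close through the amide oxygen, not through the ring C nitrogen.

**6 to 4 (through 5).** The C5–Br bond and the acyl C–Cl bond are cut, leaving the plain arylacetic acid 4. Both are activating groups placed on a position that is at once benzylic and α to a carbonyl, hence the easiest C–H to functionalise. The forward step must brominate that carbon and not ring A, which the acetate and the acidic medium should ensure.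

**4 to 3.** The O–acetyl bond is cut to give the purchasable phenol acid 3. The protection is placed first so that the same group serves the bromination, the annulation and the deoxychlorination.

**2 to 1.** The three C–Cl bonds of ring C are cut, leading to the purchasable amide 1. Because every free position of ring C ends up chlorinated, exhaustive electrophilic chlorination has a single end-point and needs no regiocontrol. It is done before the fragments are joined, so no electrophilic chlorine ever meets ring A or ring B. The demand is complete reaction at the least reactive position, C3', without damage to the primary amide.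

## Other disconnections considered

**Alternative 1:** The cut is at C2–C2' and O1–C2; ring C is taken back to a lactam and ring B is built from an isocyanide.
- **Forward key step.** 3,4-Dichloromaleimide A1 would be reduced at one carbonyl to the hydroxy lactam A2. BF3·OEt2 would ionise A2 to an N-acyliminium ion, the isocyanide carbon of the isocyano ketone A3 would add to it, and the ketone oxygen would close onto the nitrilium carbon to give A4.
- **In its favour.** Two of the ring C chlorines come from a cheap symmetrical imide, and the third could arrive together with aromatisation by deoxychlorination of the lactam carbonyl. On this point the plan is the equal of the chosen one in logic (chlorine from an oxidation level) and arguably better, since ring C never sees an electrophilic chlorination.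
- **Against it here.** The cation from A2 is destabilised by two chlorines and by cross-conjugation with the lactam. A3 belongs to a class that cyclises by itself to a 2-unsubstituted oxazole under acid or base, so the bimolecular capture has to outrun a unimolecular side reaction. A4 has C4–H, so the C4 chlorine must still be introduced by an electrophile in the presence of an anisole ring, and the methyl ether then needs BBr3.
- **Comparison.** Structurally both plans are convergent and the step count is about equal once the preparation of A3 is included. Mechanistically the chosen plan rests on one unproven step (C4 deoxychlorination), whereas this one rests on an unproven key step plus a regiochemically open chlorination.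

**Alternative 2:** The cut is N3=C2 alone, O1–C2 having been made earlier as an ester bond.
- **Forward key step.** The acid chloride A5 would O-acylate the enolate of the azido ketone A6 to the Z-configured azidovinyl ester A7. P(OEt)3 would then convert the azide into a phosphazene (Staudinger reaction) whose nitrogen condenses with the neighbouring ester carbonyl (intramolecular aza-Wittig) to give A8.
- **In its favour.** The ring closure is a known oxazole synthesis that runs under neutral conditions. The acidic N–H of ring C therefore cannot compete in the closure, which makes it better than the chosen plan on that point. Ring B is also aromatic at once, with no oxidation-level adjustment.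
- **Against it here.** A5 is an N–H pyrrole-2-carbonyl chloride and is prone to self-condensation under the basic conditions of the enolate acylation. The enol ester must be formed with Z geometry. A low-molecular-weight organic azide has to be handled. A8 again has C4–H and needs an electrophilic chlorination, although the pivalate keeps ring A quiet.
- **Comparison.** On precedent for the ring-forming step this plan is the better one. On certainty of the position of the C4 chlorine and on length (roughly three operations more, with a longer linear sequence) the chosen plan is better.

**Alternative 3:** The cuts are N3–C2 and O1–C5.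
- **Forward key step.** The azirine A9 would be acylated on nitrogen by A5 and chloride would add to the benzylic C=N carbon. The N-acyl chloroaziridine would open at the benzylic C–N bond, the amide oxygen would capture that carbon, and loss of HCl would give A10.
- **In its favour.** Two bonds and one ring are formed in one convergent step from two halves, which makes it the equal of the chosen plan in convergence. The reaction type is known, and the para-methoxy group favours the benzylic opening that leads to the 5-aryl isomer.
- **Against it here.** A9 is a strained intermediate that needs several steps via an azide or a Neber-type route. A5 has the self-condensation problem noted above. The methoxy group that helps the key step makes ring A a competitor in the later electrophilic chlorination of C4 and requires BBr3 at the end.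
- **Comparison.** Both plans build ring B from an acyl unit of ring C and a two-carbon benzylic unit. The alternative delivers the aromatic ring directly (better), but leaves C4 as C–H and is longer (worse).

Key step: step 4

Remarks on the chemistry:
- 1 is used as the source of ring C instead of a pyrrole ester, because ammonolysis of a trichloropyrrole ester with an acidic N–H is expected to be sluggish; this saves one step.
- 8 is written as its 5H-keto tautomer. It is expected to equilibrate with, and largely exist as, the 4-hydroxyoxazole, which is the form that reacts in step 5.
- C5 of 6, 7 and 8 is a racemic stereocentre that disappears on aromatisation, so the route sets no permanent stereocentre.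
- 1 and 3 are taken to be purchasable.

## Route

Step 1
Reactants: 1 1H-pyrrole-2-carboxamide
Product: 2 3,4,5-trichloro-1H-pyrrole-2-carboxamide
Conditions: NCS (3.2 equiv), MeCN–AcOH, 25 → 60 °C; aq. Na2S2O3 work-up
Reagents that add atoms: N-chlorosuccinimide, O=C1CCC(=O)N1Cl
Why: Threefold electrophilic aromatic chlorination of the pyrrole; C4' and C5' should react first and C3' last on warming, and since every free ring position is chlorinated the reaction converges on one compound. The thiosulfate work-up should return any N–Cl species to N–H.

Step 2
Reactants: 3 2-(4-hydroxyphenyl)acetic acid
Product: 4 2-(4-acetoxyphenyl)acetic acid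
Conditions: Ac2O (2.5 equiv), H2SO4 (cat.), 50 °C; then H2O, 25 °C
Reagents that add atoms: acetic anhydride, CC(=O)OC(C)=O
Why: Acid-catalysed O-acetylation of a phenol (the conditions of the aspirin preparation); any mixed anhydride at the carboxyl group is hydrolysed in the water quench while the aryl acetate survives. The acetate deactivates ring A for step 3 and is stable to every later step until the final methanolysis.

Step 3
Reactants: 4 2-(4-acetoxyphenyl)acetic acid
Product: 6 2-(4-acetoxyphenyl)-2-bromoacetyl chloride (racemic), via arylacetyl chloride 5 (not isolated)
Conditions: SOCl2 (4 equiv), 70 °C; then NBS (1.1 equiv), HBr (cat.), SOCl2–ClCH2CH2Cl, 80 °C; filtration, evaporation, used crude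
Reagents that add atoms: thionyl chloride, O=S(Cl)Cl; N-bromosuccinimide, O=C1CCC(=O)N1Br
Why: Acid chloride formation followed by HBr-catalysed enolisation and ionic α-bromination (Hell–Volhard–Zelinsky-type bromination of an acyl chloride with NBS as the bromine source). The benzylic α-C–H is the most enolisable site, and the acetoxy-substituted ring is too weakly activated to be brominated under acidic, initiator-free conditions. The new stereocentre is racemic and is lost later.

Step 4
Reactants: 2 3,4,5-trichloro-1H-pyrrole-2-carboxamide; 6 2-(4-acetoxyphenyl)-2-bromoacetyl chloride (racemic)
Product: 8 4-[4-oxo-2-(3,4,5-trichloro-1H-pyrrol-2-yl)-4,5-dihydro-1,3-oxazol-5-yl]phenyl acetate (racemic), via acyclic bromo imide 7 (not isolated)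
Conditions: pyridine (1.3 equiv), CH2Cl2–THF, 0 → 25 °C; aqueous wash, solvent exchange; NaF (3 equiv), DMF, 25 °C, under Ar
Reagents that add atoms: none
Why: Pyridine activates 6 as its acylpyridinium salt (or, after loss of HCl, as the aryl bromo ketene), and the primary carboxamide of 2 is acylated on nitrogen, directly or by O-acylation and 1,3-acyl shift, to give imide 7 (N3–C4). NaF in DMF, a weak heterogeneous base, should then let the oxygen of the ring C carbonyl in the imidate displace the benzylic bromide (O1–C5), closing ring B by a 5-exo-tet SN2 process and giving 8 after loss of HBr. The closest known reaction type is the preparation of 2-aryl-5H-oxazol-4-ones from primary amides and α-bromoacyl halides with pyridine and then NaF or Et3N. The electrophilic carbon is benzylic and α to a carbonyl, hence highly reactive in SN2 displacement, and the five-membered closure is the only one open to the imidate because closure through its nitrogen would give a three-membered ring. C5 is formed as a racemic stereocentre under no control, which is of no consequence because 8 enolises to the achiral 4-hydroxyoxazole and C5 becomes sp2 in step 5. The selectivity needed is acylation at the carboxamide nitrogen and closure through oxygen, not six-membered closure or acylation through the ring C nitrogen. It should be secured by the neutral ring C nitrogen being non-nucleophilic under pyridine (its lone pair is part of the aromatic sextet and is depleted by three chlorines and the carbonyl), by the faster five-membered closure, by the C5' chlorine that shields the ring C nitrogen from a secondary electrophile, and by choosing NaF over stronger bases to keep the ring C anion scarce. 8 is expected to be prone to autoxidation at C5 and is therefore handled under argon and used directly.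

Step 5
Reactants: 8 4-[4-oxo-2-(3,4,5-trichloro-1H-pyrrol-2-yl)-4,5-dihydro-1,3-oxazol-5-yl]phenyl acetate (racemic)
Product: 9 4-[4-chloro-2-(3,4,5-trichloro-1H-pyrrol-2-yl)-1,3-oxazol-5-yl]phenyl acetate
Conditions: POCl3 (excess), PhNEt2 (1 equiv), 90 °C; inverse quench into aq. NaOAc, 0 °C
Reagents that add atoms: phosphoryl chloride, O=P(Cl)(Cl)Cl
Why: Proposed new method: the enol form of 8 should be O-phosphorylated by POCl3; protonation at C5 by the anilinium chloride present returns the 5H form, in which C4 is an imidoyl-type carbon (C4=N3 in conjugation with O1), so chloride can add at C4, dichlorophosphate leaves, and loss of the C5 proton aromatises ring B. The closest known reaction type is the POCl3 deoxychlorination of thiazol-4(5H)-ones and thiazolidine-2,4-diones to 4-chlorothiazoles and of lactam-type hydroxy azines. The aryl acetate and the ring C chlorines are inert to POCl3.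

Step 6
Reactants: 9 4-[4-chloro-2-(3,4,5-trichloro-1H-pyrrol-2-yl)-1,3-oxazol-5-yl]phenyl acetate
Product: 10 4-[4-chloro-2-(3,4,5-trichloro-1H-pyrrol-2-yl)-1,3-oxazol-5-yl]phenol
Conditions: K2CO3 (2 equiv), MeOH, 0 → 25 °C; aq. NH4Cl
Reagents that add atoms: none
Why: Methanolysis (transesterification) of an aryl acetate by methoxide formed from K2CO3; the phenoxide is a good leaving group, so the reaction should be complete at or below room temperature. C4 is the least SNAr-active position of an oxazole, and ring C is present as its electron-rich anion under these conditions, so no C–Cl bond should be displaced.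

## Compound list

1 | 1H-pyrrole-2-carboxamide | NC(=O)c1ccc[nH]1 | starting material
2 | 3,4,5-trichloro-1H-pyrrole-2-carboxamide | NC(=O)c1[nH]c(Cl)c(Cl)c1Cl | intermediate
3 | 2-(4-hydroxyphenyl)acetic acid | OC(=O)Cc1ccc(O)cc1 | starting material
4 | 2-(4-acetoxyphenyl)acetic acid | CC(=O)Oc1ccc(CC(=O)O)cc1 | intermediate
5 | 2-(4-acetoxyphenyl)acetyl chloride | CC(=O)Oc1ccc(CC(=O)Cl)cc1 | intermediate (not isolated)
6 | 2-(4-acetoxyphenyl)-2-bromoacetyl chloride (racemic) | CC(=O)Oc1ccc(cc1)C(Br)C(Cl)=O | intermediate
7 | 4-{1-bromo-2-oxo-2-[(3,4,5-trichloro-1H-pyrrole-2-carbonyl)amino]ethyl}phenyl acetate (racemic) | CC(=O)Oc1ccc(cc1)C(Br)C(=O)NC(=O)c1[nH]c(Cl)c(Cl)c1Cl | intermediate (not isolated)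
8 | 4-[4-oxo-2-(3,4,5-trichloro-1H-pyrrol-2-yl)-4,5-dihydro-1,3-oxazol-5-yl]phenyl acetate (racemic) | CC(=O)Oc1ccc(cc1)C1OC(=NC1=O)c1[nH]c(Cl)c(Cl)c1Cl | intermediate
9 | 4-[4-chloro-2-(3,4,5-trichloro-1H-pyrrol-2-yl)-1,3-oxazol-5-yl]phenyl acetate | CC(=O)Oc1ccc(cc1)-c1oc(nc1Cl)-c1[nH]c(Cl)c(Cl)c1Cl | intermediate
10 | 4-[4-chloro-2-(3,4,5-trichloro-1H-pyrrol-2-yl)-1,3-oxazol-5-yl]phenol | Oc1ccc(-c2oc(-c3[nH]c(Cl)c(Cl)c3Cl)nc2Cl)cc1 | target

## Step count and least certain steps

Total step count: 6. Longest linear sequence: 5 (steps 2, 3, 4, 5 and 6, from 3 to 10); step 1 supplies the second fragment.

**Step 5 (proposed new method).**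
- Most likely to go wrong: the enol may be phosphorylated but the phosphate not displaced, because substitution at C4 requires the C5-protonated form, and chloride may instead add reversibly at C2 or the phosphate may simply be hydrolysed back on work-up. Thermal degradation of the electron-rich oxygenated oxazole at 90 °C is also possible.
- Fallback (known chemistry), setting out from 8 and coming back at 9:
  - O-sulfonylation of the enol with Tf2O and Et3N in CH2Cl2 at −78 °C, the established derivatisation of this ring class, should give 4-[2-(3,4,5-trichloro-1H-pyrrol-2-yl)-4-{[(trifluoromethyl)sulfonyl]oxy}-1,3-oxazol-5-yl]phenyl acetate F1.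
  - Formate reduction of the hetaryl triflate (Pd(OAc)2, PPh3, HCO2H, Et3N, DMF, 60 °C), conditions under which aryl chlorides are normally untouched, should give 4-[2-(3,4,5-trichloro-1H-pyrrol-2-yl)-1,3-oxazol-5-yl]phenyl acetate F2.
  - Electrophilic chlorination of the one free ring position, C4, with NCS (1.05 equiv, MeCN, 50 °C) should give 9. This is a known reaction of 2,5-disubstituted oxazoles, and ring A is protected from it by the acetate.

**Step 4 (key step).**
- Most likely to go wrong: loss of site selectivity in the ring closure. Once base is present the acidic ring C N–H is partly ionised, and alkylation or acylation through that nitrogen can compete with closure through oxygen. Further risks are quaternisation of pyridine by the benzylic bromide, elimination of HCl from 6 to a ketene that dimerises, and autoxidation of the enolised product at C5.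
- Fallback, setting out from 1 and 6 and coming back at 9 (the ring C chlorination is moved to the end, so that the pyrrole N–H is far less acidic than the imide N–H during the annulation):
  - The same pyridine and NaF sequence applied to 1 and 6 should give 4-[4-oxo-2-(1H-pyrrol-2-yl)-4,5-dihydro-1,3-oxazol-5-yl]phenyl acetate F3.
  - Deoxychlorination as in step 5 should give 4-[4-chloro-2-(1H-pyrrol-2-yl)-1,3-oxazol-5-yl]phenyl acetate F4.
  - NCS (3.2 equiv, MeCN–AcOH, 25 → 60 °C) should then chlorinate the three free positions of ring C, ring B being fully substituted and ring A deactivated, to give 9.

**Step 3.**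
- Most likely to go wrong: competing bromination of ring A ortho to the acetoxy group, partial cleavage of the acetate by hydrogen halide at 80 °C, and hydrolysis of the moisture-sensitive product during handling, since it cannot be purified. Halide scrambling at the acyl carbon would be harmless.
- Fallback, setting out from 4 and coming back at 7 (bromination after the acylation):
  - 4 is converted into 5 with SOCl2 alone.
  - 5 acylates 2 (pyridine, CH2Cl2–THF, 0 → 25 °C) to give 4-{2-oxo-2-[(3,4,5-trichloro-1H-pyrrole-2-carbonyl)amino]ethyl}phenyl acetate F5.
  - Wohl–Ziegler bromination of the methylene group, which is benzylic and α to the imide carbonyl (NBS, AIBN cat., PhCF3, 80 °C), should give 7, which is closed to 8 with NaF as in step 4.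

**Step 1.**
- Most likely to go wrong: incomplete chlorination at C3', the least reactive position next to the carboxamide, and oxidative side reactions at the primary amide nitrogen or over-chlorination of the ring when the reaction is forced.
- Fallback, setting out from 1 and coming back at 2 (the amide is masked as a nitrile during a more forcing chlorination):
  - Dehydration of 1 (2,4,6-trichloro-1,3,5-triazine, DMF, 25 °C) should give 1H-pyrrole-2-carbonitrile F6.
  - Exhaustive chlorination with SO2Cl2 (3.5 equiv, AcOH, 25 → 70 °C) should give 3,4,5-trichloro-1H-pyrrole-2-carbonitrile F7.
  - Acid hydration of the nitrile (conc. H2SO4, 70 °C, then ice) should return the primary amide 2.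

## Further compounds

F1 | step 5 | 4-[2-(3,4,5-trichloro-1H-pyrrol-2-yl)-4-{[(trifluoromethyl)sulfonyl]oxy}-1,3-oxazol-5-yl]phenyl acetate | CC(=O)Oc1ccc(cc1)-c1oc(nc1OS(=O)(=O)C(F)(F)F)-c1[nH]c(Cl)c(Cl)c1Cl
F2 | step 5 | 4-[2-(3,4,5-trichloro-1H-pyrrol-2-yl)-1,3-oxazol-5-yl]phenyl acetate | CC(=O)Oc1ccc(cc1)-c1cnc(o1)-c1[nH]c(Cl)c(Cl)c1Cl
F3 | step 4 | 4-[4-oxo-2-(1H-pyrrol-2-yl)-4,5-dihydro-1,3-oxazol-5-yl]phenyl acetate (racemic) | CC(=O)Oc1ccc(cc1)C1OC(=NC1=O)c1ccc[nH]1
F4 | step 4 | 4-[4-chloro-2-(1H-pyrrol-2-yl)-1,3-oxazol-5-yl]phenyl acetate | CC(=O)Oc1ccc(cc1)-c1oc(nc1Cl)-c1ccc[nH]1
F5 | step 3 | 4-{2-oxo-2-[(3,4,5-trichloro-1H-pyrrole-2-carbonyl)amino]ethyl}phenyl acetate | CC(=O)Oc1ccc(CC(=O)NC(=O)c2[nH]c(Cl)c(Cl)c2Cl)cc1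
F6 | step 1 | 1H-pyrrole-2-carbonitrile | N#Cc1ccc[nH]1
F7 | step 1 | 3,4,5-trichloro-1H-pyrrole-2-carbonitrile | N#Cc1[nH]c(Cl)c(Cl)c1Cl
A1 | alternative 1 | 3,4-dichloro-1H-pyrrole-2,5-dione (3,4-dichloromaleimide) | O=C1NC(=O)C(Cl)=C1Cl
A2 | alternative 1 | 3,4-dichloro-5-hydroxy-1,5-dihydro-2H-pyrrol-2-one (racemic) | OC1NC(=O)C(Cl)=C1Cl
A3 | alternative 1 | 2-isocyano-1-(4-methoxyphenyl)ethan-1-one | COc1ccc(cc1)C(=O)C[N+]#[C-]
A4 | alternative 1 | 3,4-dichloro-5-[5-(4-methoxyphenyl)-1,3-oxazol-2-yl]-1,5-dihydro-2H-pyrrol-2-one (racemic) | COc1ccc(cc1)-c1cnc(o1)C1NC(=O)C(Cl)=C1Cl
A5 | alternative 2 | 3,4,5-trichloro-1H-pyrrole-2-carbonyl chloride | O=C(Cl)c1[nH]c(Cl)c(Cl)c1Cl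
A6 | alternative 2 | 4-(2-azidoacetyl)phenyl pivalate | CC(C)(C)C(=O)Oc1ccc(cc1)C(=O)CN=[N+]=[N-]
A7 | alternative 2 | (Z)-2-azido-1-[4-(pivaloyloxy)phenyl]ethenyl 3,4,5-trichloro-1H-pyrrole-2-carboxylate | CC(C)(C)C(=O)Oc1ccc(cc1)/C(OC(=O)c1[nH]c(Cl)c(Cl)c1Cl)=C/N=[N+]=[N-]
A8 | alternative 2 | 4-[2-(3,4,5-trichloro-1H-pyrrol-2-yl)-1,3-oxazol-5-yl]phenyl pivalate | CC(C)(C)C(=O)Oc1ccc(cc1)-c1cnc(o1)-c1[nH]c(Cl)c(Cl)c1Cl
A9 | alternative 3 | 3-(4-methoxyphenyl)-2H-azirine | COc1ccc(cc1)C1=NC1
A10 | alternative 3 | 5-(4-methoxyphenyl)-2-(3,4,5-trichloro-1H-pyrrol-2-yl)-1,3-oxazole | COc1ccc(cc1)-c1cnc(o1)-c1[nH]c(Cl)c(Cl)c1Cl
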